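**Plan**

1. Numbering: C1 = CH2OAc, C2=C3 (Z), oxirane C6–C7, C10=C11 (E), carbinol C12, methylidene on C14, C15 = isopropyl CH. Retrosynthetic cuts in order: acetyl–O1, C11–C12, C10=C11, C8–C9, the oxirane C–O bonds, C6=C7, C14–C15.
2. Enabling feature: C12 is an oxygen-bearing sp3 carbon bonded directly to the alkene carbon C11 (a secondary allylic carbinol on a trisubstituted alkene). It can therefore be built from an α-oxygenated carbenoid carbon and an alkenyl–boron bond by a 1,2-metallate shift, the new C12–B bond then being oxidised to C12–OH.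
3. Forward: nerol gives C1–C6 with the 2Z alkene; Z-selective olefination adds C7/C8; the oxirane (the only ring) is closed on the resulting allylic alcohol; C9–C10 and then C11 with boron are attached; the C12–C16 benzoate is joined last; desilylation and selective O1-acetylation finish.
4. Stereochemistry: 2Z from nerol; 6Z (hence the cis-oxirane) from Still–Gennari olefination; 6R,7S from Sharpless epoxidation with L-(+)-diethyl tartrate; 10E from the alkenylboronate geometry carried through the stereospecific shift; 12R from (−)-sparteine-mediated lithiation (reagent control).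

Key step: step 11

Remark: the oxirane made in step 2 is racemic and is excised in step 3; TBS = tert-butyl(dimethyl)silyl, B(pin) = 4,4,5,5-tetramethyl-1,3,2-dioxaborolan-2-yl, TIB = 2,4,6-tri(propan-2-yl)benzoyl; nerol, 3-bromobut-3-en-1-ol, (−)-sparteine and the reagents named are taken as purchasable.

**Route**

Step 1
Reactants: 1 nerol, (2Z)-3,7-dimethylocta-2,6-dien-1-ol
Product: 2 tert-butyl{[(2Z)-3,7-dimethylocta-2,6-dien-1-yl]oxy}dimethylsilane
Conditions: TBSCl, imidazole, CH2Cl2, 0 °C to rt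
Reagents that add atoms: tert-butyldimethylsilyl chloride, CC(C)(C)[Si](C)(C)Cl
Why: Imidazole-promoted silylation of the primary allylic alcohol masks O1 for the basic and organometallic steps that follow.

Step 2
Reactants: 2 tert-butyl{[(2Z)-3,7-dimethylocta-2,6-dien-1-yl]oxy}dimethylsilane
Product: 3 tert-butyl{[(2Z)-5-(3,3-dimethyloxiran-2-yl)-3-methylpent-2-en-1-yl]oxy}dimethylsilane (racemic)
Conditions: mCPBA (1.05 equiv), NaHCO3, CH2Cl2, −20 to 0 °C
Reagents that add atoms: 3-chloroperoxybenzoic acid, OOC(=O)c1cccc(Cl)c1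
Why: Prilezhaev epoxidation is electrophilic and should prefer the distal, more electron-rich alkene of the neryl chain over the C2=C3 alkene, which is deactivated inductively by the allylic silyloxy group.

Step 3
Reactants: 3 tert-butyl{[(2Z)-5-(3,3-dimethyloxiran-2-yl)-3-methylpent-2-en-1-yl]oxy}dimethylsilane
Product: 4 (4Z)-6-(TBSO)-4-methylhex-4-enal
Conditions: H5IO6, THF/Et2O, 0 °C
Reagents that add atoms: none
Why: Periodic acid opens the oxirane and cleaves the resulting glycol (Malaprade-type cleavage), releasing acetone and leaving the aldehyde at the future C6 without touching the Z-alkene.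

Step 4
Reactants: 4 (4Z)-6-(TBSO)-4-methylhex-4-enal
Product: 5 methyl (2Z,6Z)-8-(TBSO)-2,6-dimethylocta-2,6-dienoate
Conditions: (CF3CH2O)2P(O)CH(CH3)CO2CH3, KN(SiMe3)2, 18-crown-6, THF, −78 °C
Reagents that add atoms: methyl 2-[bis(2,2,2-trifluoroethoxy)phosphoryl]propanoate, COC(=O)C(C)P(=O)(OCC(F)(F)F)OCC(F)(F)F
Why: Still–Gennari olefination under dissociating conditions should give the (Z)-2-methyl enoate by fast, kinetically controlled elimination, which fixes the 6Z geometry that later becomes the cis-oxirane.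

Step 5
Reactants: 5 methyl (2Z,6Z)-8-(TBSO)-2,6-dimethylocta-2,6-dienoate
Product: 6 (2Z,6Z)-8-(TBSO)-2,6-dimethylocta-2,6-dien-1-ol
Conditions: iBu2AlH, CH2Cl2, −78 °C; aqueous potassium sodium tartrate
Reagents that add atoms: none
Why: 1,2-Reduction of the enoate by the aluminium hydride at low temperature gives the allylic alcohol without changing either alkene geometry or the silyl ether.

Step 6
Reactants: 6 (2Z,6Z)-8-(TBSO)-2,6-dimethylocta-2,6-dien-1-ol
Product: 7 [(2S,3R)-3-[(3Z)-5-(TBSO)-3-methylpent-3-en-1-yl]-2-methyloxiran-2-yl]methanol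
Conditions: Ti(OiPr)4, L-(+)-diethyl tartrate, tBuOOH, 4 Å molecular sieves, CH2Cl2, −20 °C
Reagents that add atoms: tert-butyl hydroperoxide, CC(C)(C)OO
Why: Sharpless asymmetric epoxidation is directed by the free allylic hydroxyl, so only C6=C7 reacts; the L-(+)-tartrate–titanium complex should deliver oxygen to the face that gives 6R,7S (target numbering), and the Z geometry is carried stereospecifically into the cis-oxirane.

Step 7
Reactants: 7 [(2S,3R)-3-[(3Z)-5-(TBSO)-3-methylpent-3-en-1-yl]-2-methyloxiran-2-yl]methanol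
Product: 9 tert-butyl{[(2Z)-5-[(2R,3S)-3-(but-3-en-1-yl)-3-methyloxiran-2-yl]-3-methylpent-2-en-1-yl]oxy}dimethylsilane, via epoxy triflate 8 (not isolated)
Conditions: Tf2O, 2,6-lutidine, CH2Cl2, −78 °C; then transfer into CH2=CHCH2MgBr (excess), CuBr·SMe2 (cat.), Et2O, −78 to −40 °C
Reagents that add atoms: trifluoromethanesulfonic anhydride (atoms kept in 8 only), O=S(=O)(OS(=O)(=O)C(F)(F)F)C(F)(F)F; allylmagnesium bromide, C=CC[Mg]Br
Why: Copper-catalysed coupling of a primary alkyl triflate with a Grignard reagent; the triflate beside the oxirane should be displaced at low temperature faster than the hindered trisubstituted oxirane is opened, so C8–C9 forms with the ring intact.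

Step 8
Reactants: 9 tert-butyl{[(2Z)-5-[(2R,3S)-3-(but-3-en-1-yl)-3-methyloxiran-2-yl]-3-methylpent-2-en-1-yl]oxy}dimethylsilane
Product: 10 tert-butyl{[(2Z)-3-methyl-5-[(2R,3S)-3-methyl-3-[(3Z)-4-B(pin)-pent-3-en-1-yl]oxiran-2-yl]pent-2-en-1-yl]oxy}dimethylsilane (boron trans to the chain across C10=C11)
Conditions: CH2=C(CH3)B(pin) (3 equiv), second-generation Grubbs catalyst RuCl2(=CHPh)(PCy3)(H2IMes) (5 mol %), CH2Cl2, 40 °C
Reagents that add atoms: 2-propenylboronic acid pinacol ester, C=C(C)B1OC(C)(C)C(C)(C)O1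
Why: Olefin cross-metathesis of the monosubstituted alkene with the 1,1-disubstituted boronate should place the bulky pinacolboryl group trans to the chain in the new trisubstituted alkene, while the trisubstituted C2=C3 alkene and the oxirane stay inert to the ruthenium carbene.

Step 9
Reactants: 11 3-bromobut-3-en-1-ol
Product: 12 4-methyl-3-methylidenepentan-1-ol
Conditions: iPrMgCl (2.5 equiv), PdCl2(dppf) (cat.), THF, 0 °C to rt
Reagents that add atoms: isopropylmagnesium chloride, CC(C)[Mg]Cl
Why: Kumada coupling of the alkenyl bromide (as its magnesium alkoxide) with the secondary Grignard reagent; the wide-bite-angle dppf ligand favours reductive elimination over β-hydride elimination, so the isopropyl group should be transferred without isomerisation.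

Step 10
Reactants: 12 4-methyl-3-methylidenepentan-1-ol
Product: 13 4-methyl-3-methylidenepentyl 2,4,6-tri(propan-2-yl)benzoate
Conditions: 2,4,6-tri(propan-2-yl)benzoic acid, PPh3, DIAD, THF, 0 °C to rt
Reagents that add atoms: 2,4,6-tri(propan-2-yl)benzoic acid, CC(C)c1cc(C(C)C)c(C(=O)O)c(C(C)C)c1
Why: Mitsunobu esterification of the primary alcohol installs the hindered benzoate that directs α-lithiation and later acts as the leaving group.

Step 11
Reactants: 13 4-methyl-3-methylidenepentyl 2,4,6-tri(propan-2-yl)benzoate; 10 tert-butyl{[(2Z)-3-methyl-5-[(2R,3S)-3-methyl-3-[(3Z)-4-B(pin)-pent-3-en-1-yl]oxiran-2-yl]pent-2-en-1-yl]oxy}dimethylsilane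
Product: 17 (2Z,6R,7S,10E,12R)-1-(TBSO)-6,7-epoxy-3,7,11,15-tetramethyl-14-methylidenehexadeca-2,10-dien-12-ol, via lithiated benzoate 14 (not isolated), via boronate complex 15 (not isolated), via allylic boronic ester 16 (not isolated)
Conditions: 13 (1.3 equiv), sBuLi (1.25 equiv), (−)-sparteine (1.3 equiv), Et2O, −78 °C, 5 h; add 10 (1.0 equiv), −78 °C, 1 h; then 35 °C, 12 h; then NaOH (2 M aq.), H2O2 (30 % aq.), THF, 0 °C to rt
Reagents that add atoms: sec-butyllithium (lithium kept in 14 and 15 only), CCC(C)[Li]; hydrogen peroxide (oxygen of the C12 hydroxyl), OO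
Why: sBuLi/(−)-sparteine removes the pro-S proton next to the benzoate oxygen to give the configurationally stable (S)-organolithium 14, which attacks the boron of 10 with retention to form boronate 15; on warming, the alkenyl group shifts from boron to C12 anti-periplanar to the departing benzoate (1,2-metallate rearrangement, inversion at C12, alkene geometry retained), and oxidation of the C–B bond of 16 with retention should give the 12R alcohol. The closest known reaction type is lithiation–borylation (Matteson-type homologation) of alkenyl boronic esters with sparteine-derived α-oxyalkyllithiums to give α-chiral allylic boronic esters. No ring is closed. The only new stereocentre, C12, is set by the chiral diamine (reagent control) independently of the remote C6/C7 centres, and the C10=C11 geometry is that of 10. The step needs the organolithium to choose boron over the oxirane and the silyl ether, which the very fast boronate formation at −78 °C and the absence of any Lewis acid additive (the benzoate leaves unaided) should secure; the allylic pinacol boronate 16 should also not undergo 1,3-borotropic shift before it is oxidised.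

Step 12
Reactants: 17 (2Z,6R,7S,10E,12R)-1-(TBSO)-6,7-epoxy-3,7,11,15-tetramethyl-14-methylidenehexadeca-2,10-dien-12-ol
Product: 18 (2Z,6R,7S,10E,12R)-6,7-epoxy-3,7,11,15-tetramethyl-14-methylidenehexadeca-2,10-diene-1,12-diol
Conditions: Bu4NF, THF, 0 °C to rt
Reagents that add atoms: none
Why: Fluoride-mediated desilylation cleaves only the Si–O bond; the oxirane and the alkenes are inert under these nearly neutral conditions.

Step 13
Reactants: 18 (2Z,6R,7S,10E,12R)-6,7-epoxy-3,7,11,15-tetramethyl-14-methylidenehexadeca-2,10-diene-1,12-diol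
Product: 19 (2Z,6R,7S,10E,12R)-6,7-epoxy-12-hydroxy-3,7,11,15-tetramethyl-14-methylidenehexadeca-2,10-dien-1-yl acetate
Conditions: AcCl (1.05 equiv), 2,4,6-collidine, CH2Cl2, −78 °C
Reagents that add atoms: acetyl chloride, CC(Cl)=O
Why: Kinetically chemoselective acylation: acetyl chloride with the hindered pyridine base at low temperature should acylate the unhindered primary allylic hydroxyl much faster than the secondary C12 hydroxyl flanked by a trisubstituted alkene carbon.

**Compound list**

1 | nerol, (2Z)-3,7-dimethylocta-2,6-dien-1-ol | CC(C)=CCC/C(C)=C\CO | starting material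
2 | tert-butyl{[(2Z)-3,7-dimethylocta-2,6-dien-1-yl]oxy}dimethylsilane | CC(C)=CCC/C(C)=C\CO[Si](C)(C)C(C)(C)C | intermediate
3 | tert-butyl{[(2Z)-5-(3,3-dimethyloxiran-2-yl)-3-methylpent-2-en-1-yl]oxy}dimethylsilane (racemic) | CC1(C)OC1CC/C(C)=C\CO[Si](C)(C)C(C)(C)C | intermediate
4 | (4Z)-6-(TBSO)-4-methylhex-4-enal | O=CCC/C(C)=C\CO[Si](C)(C)C(C)(C)C | intermediate
5 | methyl (2Z,6Z)-8-(TBSO)-2,6-dimethylocta-2,6-dienoate | COC(=O)/C(C)=C\CC/C(C)=C\CO[Si](C)(C)C(C)(C)C | intermediate
6 | (2Z,6Z)-8-(TBSO)-2,6-dimethylocta-2,6-dien-1-ol | OC/C(C)=C\CC/C(C)=C\CO[Si](C)(C)C(C)(C)C | intermediate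
7 | [(2S,3R)-3-[(3Z)-5-(TBSO)-3-methylpent-3-en-1-yl]-2-methyloxiran-2-yl]methanol | OC[C@]1(C)O[C@@H]1CC/C(C)=C\CO[Si](C)(C)C(C)(C)C | intermediate
8 | [(2S,3R)-3-[(3Z)-5-(TBSO)-3-methylpent-3-en-1-yl]-2-methyloxiran-2-yl]methyl trifluoromethanesulfonate | FC(F)(F)S(=O)(=O)OC[C@]1(C)O[C@@H]1CC/C(C)=C\CO[Si](C)(C)C(C)(C)C | intermediate
9 | tert-butyl{[(2Z)-5-[(2R,3S)-3-(but-3-en-1-yl)-3-methyloxiran-2-yl]-3-methylpent-2-en-1-yl]oxy}dimethylsilane | C=CCC[C@]1(C)O[C@@H]1CC/C(C)=C\CO[Si](C)(C)C(C)(C)C | intermediate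
10 | tert-butyl{[(2Z)-3-methyl-5-[(2R,3S)-3-methyl-3-[(3Z)-4-B(pin)-pent-3-en-1-yl]oxiran-2-yl]pent-2-en-1-yl]oxy}dimethylsilane | CC1(C)OB(/C(C)=C/CC[C@]2(C)O[C@@H]2CC/C(C)=C\CO[Si](C)(C)C(C)(C)C)OC1(C)C | intermediate
11 | 3-bromobut-3-en-1-ol | C=C(Br)CCO | starting material
12 | 4-methyl-3-methylidenepentan-1-ol | C=C(CCO)C(C)C | intermediate
13 | 4-methyl-3-methylidenepentyl 2,4,6-tri(propan-2-yl)benzoate | C=C(CCOC(=O)c1c(C(C)C)cc(C(C)C)cc1C(C)C)C(C)C | intermediate
14 | (1S)-1-lithio-4-methyl-3-methylidenepentyl 2,4,6-tri(propan-2-yl)benzoate (as its (−)-sparteine complex) | C=C(C[C@H]([Li])OC(=O)c1c(C(C)C)cc(C(C)C)cc1C(C)C)C(C)C | intermediate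
15 | lithium boronate complex of 14 and 10 (tetracoordinate boron bearing the pinacolato group, the C11 alkenyl carbon and the (S)-configured C12 that still carries the benzoate) | [Li+].C=C(C[C@H]([B-]1(/C(C)=C/CC[C@]2(C)O[C@@H]2CC/C(C)=C\CO[Si](C)(C)C(C)(C)C)OC(C)(C)C(C)(C)O1)OC(=O)c1c(C(C)C)cc(C(C)C)cc1C(C)C)C(C)C | intermediate
16 | (2Z,6R,7S,10E,12R)-1-(TBSO)-6,7-epoxy-3,7,11,15-tetramethyl-14-methylidene-12-B(pin)-hexadeca-2,10-diene | C=C(C[C@@H](B1OC(C)(C)C(C)(C)O1)/C(C)=C/CC[C@]2(C)O[C@@H]2CC/C(C)=C\CO[Si](C)(C)C(C)(C)C)C(C)C | intermediate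
17 | (2Z,6R,7S,10E,12R)-1-(TBSO)-6,7-epoxy-3,7,11,15-tetramethyl-14-methylidenehexadeca-2,10-dien-12-ol | C=C(C[C@@H](O)/C(C)=C/CC[C@]1(C)O[C@@H]1CC/C(C)=C\CO[Si](C)(C)C(C)(C)C)C(C)C | intermediate
18 | (2Z,6R,7S,10E,12R)-6,7-epoxy-3,7,11,15-tetramethyl-14-methylidenehexadeca-2,10-diene-1,12-diol | C=C(C[C@@H](O)/C(C)=C/CC[C@]1(C)O[C@@H]1CC/C(C)=C\CO)C(C)C | intermediate
19 | (2Z,6R,7S,10E,12R)-6,7-epoxy-12-hydroxy-3,7,11,15-tetramethyl-14-methylidenehexadeca-2,10-dien-1-yl acetate | C=C(C[C@@H](O)/C(C)=C/CC[C@]1(C)O[C@@H]1CC/C(C)=C\COC(C)=O)C(C)C | target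

**Totals**

Total step count: 13. Longest linear sequence: 11 steps (steps 1–8, then 11–13).

**Steps most likely to fail**

Step 8. The risk is loss of control over the geometry of the new trisubstituted C10=C11 bond (boron ending cis to the chain) together with slow turnover of the 1,1-disubstituted boronate. The fallback sets out from 7 and reaches the same boronate through an alkyne. The triflate 8 would be displaced with 1-lithiobut-2-yne (but-2-yne, nBuLi, THF, −78 °C) to give the methyl alkyne tert-butyl{[(2Z)-3-methyl-5-[(2R,3S)-3-methyl-3-(pent-3-yn-1-yl)oxiran-2-yl]pent-2-en-1-yl]oxy}dimethylsilane F1. Copper-catalysed syn-protoboration (CuCl, NaOtBu, P(p-tolyl)3, B2pin2, MeOH, THF) would then add boron and hydrogen to the same face, with boron at the less hindered methyl-bearing carbon. The geometry is thus fixed by the mechanism; any regioisomer would be removed by chromatography. The route is rejoined at 10.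

Step 11. The risk is attack of the organolithium on the oxirane, an incomplete 1,2-shift, or partial loss of configuration of the lithiated benzoate before it is trapped. The fallback sets out from 10 and 12 and forms the same C11–C12 bond by carbonyl addition.
- Base-first iododeboronation of 10 (NaOH, then I2, THF/H2O, 0 °C; retention) would give the alkenyl iodide tert-butyl{[(2Z)-5-[(2R,3S)-3-[(3E)-4-iodopent-3-en-1-yl]-3-methyloxiran-2-yl]-3-methylpent-2-en-1-yl]oxy}dimethylsilane F2.
- Dess–Martin oxidation of 12 would give 4-methyl-3-methylidenepentanal F3, used at once.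
- Nozaki–Hiyama–Kishi coupling (CrCl2, NiCl2 cat., DMSO) would give the allylic alcohol as both C12 epimers, (2Z,6R,7S,10E,12RS)-1-(TBSO)-6,7-epoxy-3,7,11,15-tetramethyl-14-methylidenehexadeca-2,10-dien-12-ol F4.
- Dess–Martin oxidation would give the enone (2Z,6R,7S,10E)-1-(TBSO)-6,7-epoxy-3,7,11,15-tetramethyl-14-methylidenehexadeca-2,10-dien-12-one F5.
- Corey–Bakshi–Shibata reduction with (S)-2-methyl-CBS-oxazaborolidine and catecholborane, the α-methylalkenyl group acting as the large substituent, should set 12R and rejoin the route at 17.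

Step 7. The risk is opening of the oxirane by the allyl nucleophile or its magnesium salts, or ionisation of the hindered triflate before substitution. The fallback sets out from 7 and avoids substitution at C8.
- Parikh–Doering oxidation (SO3·pyridine, DMSO, iPr2NEt) would give the epoxy aldehyde (2R,3R)-3-[(3Z)-5-(TBSO)-3-methylpent-3-en-1-yl]-2-methyloxirane-2-carbaldehyde F6, which has no enolisable centre at C7.
- Wittig methylenation (Ph3P=CH2, THF) would give the vinyl oxirane tert-butyl{[(2Z)-5-[(2R,3S)-3-ethenyl-3-methyloxiran-2-yl]-3-methylpent-2-en-1-yl]oxy}dimethylsilane F7.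
- Hydroboration of the vinyl group with 9-borabicyclo[3.3.1]nonane would give the B-alkylborane 9-{2-[(2S,3R)-3-[(3Z)-5-(TBSO)-3-methylpent-3-en-1-yl]-2-methyloxiran-2-yl]ethyl}-9-borabicyclo[3.3.1]nonane F8, not isolated.
- B-alkyl Suzuki–Miyaura coupling with vinyl bromide (PdCl2(dppf), K3PO4, THF/DMF/H2O) would then rejoin the route at 9.

**Further compounds**

F1 | step 8 | tert-butyl{[(2Z)-3-methyl-5-[(2R,3S)-3-methyl-3-(pent-3-yn-1-yl)oxiran-2-yl]pent-2-en-1-yl]oxy}dimethylsilane | CC#CCC[C@]1(C)O[C@@H]1CC/C(C)=C\CO[Si](C)(C)C(C)(C)C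
F2 | step 11 | tert-butyl{[(2Z)-5-[(2R,3S)-3-[(3E)-4-iodopent-3-en-1-yl]-3-methyloxiran-2-yl]-3-methylpent-2-en-1-yl]oxy}dimethylsilane | I/C(C)=C/CC[C@]1(C)O[C@@H]1CC/C(C)=C\CO[Si](C)(C)C(C)(C)C
F3 | step 11 | 4-methyl-3-methylidenepentanal | C=C(CC=O)C(C)C
F4 | step 11 | (2Z,6R,7S,10E,12RS)-1-(TBSO)-6,7-epoxy-3,7,11,15-tetramethyl-14-methylidenehexadeca-2,10-dien-12-ol (both C12 epimers) | C=C(CC(O)/C(C)=C/CC[C@]1(C)O[C@@H]1CC/C(C)=C\CO[Si](C)(C)C(C)(C)C)C(C)C
F5 | step 11 | (2Z,6R,7S,10E)-1-(TBSO)-6,7-epoxy-3,7,11,15-tetramethyl-14-methylidenehexadeca-2,10-dien-12-one | C=C(CC(=O)/C(C)=C/CC[C@]1(C)O[C@@H]1CC/C(C)=C\CO[Si](C)(C)C(C)(C)C)C(C)C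
F6 | step 7 | (2R,3R)-3-[(3Z)-5-(TBSO)-3-methylpent-3-en-1-yl]-2-methyloxirane-2-carbaldehyde | O=C[C@]1(C)O[C@@H]1CC/C(C)=C\CO[Si](C)(C)C(C)(C)C
F7 | step 7 | tert-butyl{[(2Z)-5-[(2R,3S)-3-ethenyl-3-methyloxiran-2-yl]-3-methylpent-2-en-1-yl]oxy}dimethylsilane | C=C[C@]1(C)O[C@@H]1CC/C(C)=C\CO[Si](C)(C)C(C)(C)C
F8 | step 7 | 9-{2-[(2S,3R)-3-[(3Z)-5-(TBSO)-3-methylpent-3-en-1-yl]-2-methyloxiran-2-yl]ethyl}-9-borabicyclo[3.3.1]nonane | C1CC2CCCC(C1)B2CC[C@]3(C)O[C@@H]3CC/C(C)=C\CO[Si](C)(C)C(C)(C)C
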